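**Retrosynthetic overview**
- The route rests on one atom. In the chain ring A–C(=O)–CH2–C(=O)–ring B, the carbonyl carbon on C1' of ring A (the 2'-OMe, 3'-prenyl, 4'-OH ring) has only two skeletal bonds, to aryl C1' and to the central CH2. It is cut out as carbon monoxide, which breaks both bonds at once.
- This leaves a ring A aryl bromide (Br on C1'), CO and the methyl ketone of ring B. Both phenols are masked as TIPS ethers, which are removed last with buffered fluoride.
- The ring A bromide comes from 4-bromoresorcinol. Its bromine already marks C1'. Iodine placed between the two oxygens marks C3' and is later exchanged for prenyl while the C–Br bond is kept. The two hydroxyls are told apart by crowding: TIPS goes on the open one, methyl on the one between Br and I.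
- No ring is formed anywhere, since both benzene rings are bought, and no stereocentre is set.

Key step: step 6

Remark on the chemistry: the target has no stereocentre and its alkene carries two identical methyl groups, so it is achiral and there is no enantiomer to choose. It is drawn as the diketone but should exist largely as the chelated enol. "Prenyl" means 3-methylbut-2-en-1-yl.

Step 1
Reactants: 1 4-bromoresorcinol (4-bromobenzene-1,3-diol)
Product: 2 4-bromo-2-iodobenzene-1,3-diol
Conditions: I2 (1.0 equiv), NaHCO3 (1.1 equiv), H2O, 0 °C → rt; Na2S2O3, near-neutral work-up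
Reagents that add atoms: iodine, II
Why: Electrophilic aromatic iodination of a resorcinol with I2 in weakly basic water is the known way to place iodine on the carbon flanked by both hydroxyls (as in the preparation of 2-iodoresorcinol), and in 1 that carbon (C2) is doubly ortho-activated while the C–Br bond is inert, so one equivalent of iodine should give 2.

Step 2
Reactants: 2 4-bromo-2-iodobenzene-1,3-diol
Product: 3 6-bromo-2-iodo-3-(triisopropylsilyloxy)phenol
Conditions: TIPSCl (1.05 equiv), imidazole (2.0 equiv), DMF, 0 °C → rt
Reagents that add atoms: triisopropylsilyl chloride, CC(C)[Si](Cl)(C(C)C)C(C)C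
Why: In this sterically governed silyl ether formation the hydroxyl para to bromine has only iodine as ortho neighbour, whereas the other is wedged between iodine and bromine and is only slightly more acidic, so the bulky TIPS group should settle on the open oxygen.

Step 3
Reactants: 3 6-bromo-2-iodo-3-(triisopropylsilyloxy)phenol
Product: 4 (4-bromo-2-iodo-3-methoxyphenoxy)triisopropylsilane
Conditions: MeI (1.5 equiv), K2CO3 (1.5 equiv), acetone, rt → 40 °C
Reagents that add atoms: iodomethane, CI
Why: In this Williamson etherification the remaining phenol, acidified by two ortho halogens, is deprotonated by carbonate and the small electrophile still reaches the crowded phenoxide, while the aryl TIPS ether tolerates dry K2CO3 in acetone.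

Step 4
Reactants: 4 (4-bromo-2-iodo-3-methoxyphenoxy)triisopropylsilane; 5 prenyl bromide (1-bromo-3-methylbut-2-ene)
Product: 7 (4-bromo-3-methoxy-2-prenylphenoxy)triisopropylsilane, via arylmagnesium chloride 6 (not isolated)
Conditions: i-PrMgCl·LiCl (1.1 equiv), THF, −20 °C; then CuI (10 mol%), 5 (1.4 equiv), −20 → 0 °C; aq NH4Cl
Reagents that add atoms: none
Why: Iodine–magnesium exchange with the LiCl-activated Grignard reagent takes C–I far faster than C–Br and is assisted by the two flanking oxygens, and copper-catalysed allylic substitution with all of 6 present (diarylcuprate regime) should attack the primary carbon of 5 (SN2), because the transposed mode would build a quaternary carbon between two ortho substituents and O-to-C silyl migration is not expected at magnesium below 0 °C.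

Step 5
Reactants: 8 4'-hydroxyacetophenone
Product: 9 1-[4-(triisopropylsilyloxy)phenyl]ethanone
Conditions: TIPSCl (1.1 equiv), imidazole (2.0 equiv), DMF, rt
Reagents that add atoms: triisopropylsilyl chloride, CC(C)[Si](Cl)(C(C)C)C(C)C
Why: This is a standard silyl ether formation on an unhindered phenol, with TIPS chosen because it resists the hindered amide base and the enolate of step 6 better than smaller silyl groups and leaves later without acid or hydrogen.

Step 6
Reactants: 7 (4-bromo-3-methoxy-2-prenylphenoxy)triisopropylsilane; 9 1-[4-(triisopropylsilyloxy)phenyl]ethanone; 10 carbon monoxide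
Product: 13 1-[2-methoxy-3-prenyl-4-(triisopropylsilyloxy)phenyl]-3-[4-(triisopropylsilyloxy)phenyl]propane-1,3-dione, via sodium enolate 11 (not isolated), via sodium diketonate 12 (not isolated)
Conditions: 9 (2.0 equiv), NaHMDS (2.0 equiv), THF, rt; then 7, Pd(dba)2 (5 mol%), dppp (5 mol%), CO (ca. 1.5 equiv, sealed two-chamber vessel), THF, 80 °C; cold 1 M HCl quench
Reagents that add atoms: none
Why: Pd(0)/dppp inserts into the C1'–Br bond of 7, CO migrates into the aryl–Pd bond to give an aroylpalladium(II) complex, enolate 11 replaces bromide and C–C reductive elimination closes the cycle, so the C1'–C(=O) and C(=O)–CH2 bonds are both made at the incoming CO carbon. The reaction type is the known palladium-catalysed carbonylative α-arylation of aryl ketones with aryl bromides (Pd(dba)2/dppp, NaHMDS, near-stoichiometric CO), established for electron-rich bromoanisoles and for acetophenones, so only the substrate is new. No ring is closed and no stereocentre is created. The selectivity needed is carbonylation ahead of enolate coupling: CO insertion relieves the crowding between palladium and the out-of-plane 2'-methoxy group, and the small-bite chelate dppp is a poor ligand for direct aryl–enolate reductive elimination, so the CO-free α-aryl ketone should stay minor. The second equivalent of 11 deprotonates the product at once to the chelated diketonate 12, which is too stabilised to be acylated or arylated again and is released as 13 only on the acidic quench. The prenyl alkene is trisubstituted and meta to the metal, out of reach for acyl-Heck cyclisation, the TIPS ethers keep the phenols from trapping the aroylpalladium as aryl esters, and stray loss of a silyl group would only anticipate step 7.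

Step 7
Reactants: 13 1-[2-methoxy-3-prenyl-4-(triisopropylsilyloxy)phenyl]-3-[4-(triisopropylsilyloxy)phenyl]propane-1,3-dione
Product: 14 1-[4-hydroxy-2-methoxy-3-(3-methylbut-2-en-1-yl)phenyl]-3-(4-hydroxyphenyl)propane-1,3-dione
Conditions: TBAF (2.5 equiv), AcOH (2.5 equiv), THF, 0 °C → rt
Reagents that add atoms: none
Why: Fluoride-induced cleavage of both aryl silyl ethers is driven by Si–F bond formation, and the acetic acid buffer keeps the medium too mild for retro-Claisen cleavage of the diketone and far too weakly acidic to cyclise the ortho-prenyl phenol to a chroman.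

**Compound list**
1 | 4-bromoresorcinol | Oc1ccc(Br)c(O)c1 | starting material
2 | 4-bromo-2-iodobenzene-1,3-diol | Oc1ccc(Br)c(O)c1I | intermediate
3 | 6-bromo-2-iodo-3-(triisopropylsilyloxy)phenol | Oc1c(Br)ccc(O[Si](C(C)C)(C(C)C)C(C)C)c1I | intermediate
4 | (4-bromo-2-iodo-3-methoxyphenoxy)triisopropylsilane | COc1c(Br)ccc(O[Si](C(C)C)(C(C)C)C(C)C)c1I | intermediate
5 | prenyl bromide | CC(C)=CCBr | starting material
6 | [3-bromo-2-methoxy-6-(triisopropylsilyloxy)phenyl]magnesium chloride (not isolated) | COc1c(Br)ccc(O[Si](C(C)C)(C(C)C)C(C)C)c1[Mg]Cl | intermediate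
7 | (4-bromo-3-methoxy-2-prenylphenoxy)triisopropylsilane | COc1c(Br)ccc(O[Si](C(C)C)(C(C)C)C(C)C)c1CC=C(C)C | intermediate
8 | 4'-hydroxyacetophenone | CC(=O)c1ccc(O)cc1 | starting material
9 | 1-[4-(triisopropylsilyloxy)phenyl]ethanone | CC(=O)c1ccc(O[Si](C(C)C)(C(C)C)C(C)C)cc1 | intermediate
10 | carbon monoxide | [C-]#[O+] | starting material
11 | sodium enolate of 9 (not isolated) | [Na+].C=C([O-])c1ccc(O[Si](C(C)C)(C(C)C)C(C)C)cc1 | intermediate
12 | sodium (Z)-diketonate of 13, chelated form (not isolated) | [Na+].COc1c(C(=O)/C=C(\[O-])c2ccc(O[Si](C(C)C)(C(C)C)C(C)C)cc2)ccc(O[Si](C(C)C)(C(C)C)C(C)C)c1CC=C(C)C | intermediate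
13 | 1-[2-methoxy-3-prenyl-4-(triisopropylsilyloxy)phenyl]-3-[4-(triisopropylsilyloxy)phenyl]propane-1,3-dione | COc1c(C(=O)CC(=O)c2ccc(O[Si](C(C)C)(C(C)C)C(C)C)cc2)ccc(O[Si](C(C)C)(C(C)C)C(C)C)c1CC=C(C)C | intermediate
14 | 1-[4-hydroxy-2-methoxy-3-(3-methylbut-2-en-1-yl)phenyl]-3-(4-hydroxyphenyl)propane-1,3-dione (achiral) | COc1c(C(=O)CC(=O)c2ccc(O)cc2)ccc(O)c1CC=C(C)C | target

Total step count: 7. Longest linear sequence: 6 (steps 1, 2, 3, 4, 6, 7).

**Steps most likely to fail**

Step 6.
- **What may go wrong:** Oxidative addition at the electron-rich, ortho-substituted C–Br bond may be slow. Palladium may be saturated by CO. The enolate may couple before CO inserts. The silyl ethers may erode in hot base.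
- **Fallback:** It sets out from 7 and comes back at 13, building the same carbonyl carbon stepwise.
  - Bromine–lithium exchange of 7 (n-BuLi, THF, −78 °C) and formylation with DMF should give 2-methoxy-3-prenyl-4-(triisopropylsilyloxy)benzaldehyde F1.
  - Aldol addition of the lithium enolate of 9 (LDA, THF, −78 °C) to it should give racemic 3-hydroxy-3-[2-methoxy-3-prenyl-4-(triisopropylsilyloxy)phenyl]-1-[4-(triisopropylsilyloxy)phenyl]propan-1-one F2.
  - Oxidation of its carbinol with Dess–Martin periodinane (NaHCO3, CH2Cl2) erases the transient stereocentre and gives 13.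

Step 1.
- **What may go wrong:** Iodine may enter at C6 instead of between the oxygens. Double iodination or migration of iodine during an acidic work-up is also possible.
- **Fallback:** It sets out from 1 and comes back at 7, using no iodide and no organomagnesium reagent.
  - Silylation of 1 with one equivalent of TIPSCl/imidazole at the hydroxyl para to bromine, which has no ortho substituent, should give 2-bromo-5-(triisopropylsilyloxy)phenol F3.
  - Copper-catalysed O-alkylation with 3-chloro-3-methylbut-1-yne (CuCl2 cat., DBU, MeCN, 0 °C) gives [4-bromo-3-(2-methylbut-3-yn-2-yloxy)phenoxy]triisopropylsilane F4.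
  - Semihydrogenation over Lindlar catalyst (H2, quinoline, EtOAc) gives [4-bromo-3-(2-methylbut-3-en-2-yloxy)phenoxy]triisopropylsilane F5.
  - Aromatic Claisen rearrangement (PhNEt2, about 130 °C) can rearomatise only at the one free ortho carbon, the one between the oxygens, because the other ortho carbon carries bromine. With allyl inversion it gives 6-bromo-2-prenyl-3-(triisopropylsilyloxy)phenol F6.
  - Williamson methylation as in step 3 then gives 7.

Step 4.
- **What may go wrong:** Allylic transposition may occur during C–C bond formation. Capture of the crowded arylmetal by the substituted allyl electrophile may be sluggish, leaving time for protonation.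
- **Fallback:** It sets out from 4 and comes back at 7, building the prenyl group in two stages.
  - Grignard reagent 6, made as before, is trapped with symmetrical and more reactive allyl bromide (CuI cat., THF, −20 → 0 °C). This gives (2-allyl-4-bromo-3-methoxyphenoxy)triisopropylsilane F7, for which the two substitution modes give the same product.
  - Olefin cross-metathesis with excess 2-methylbut-2-ene (second-generation Grubbs catalyst, CH2Cl2, 40 °C) then installs the gem-dimethyl terminus and gives 7.

**Further compounds**
F1 | step 6 | 2-methoxy-3-prenyl-4-(triisopropylsilyloxy)benzaldehyde | COc1c(C=O)ccc(O[Si](C(C)C)(C(C)C)C(C)C)c1CC=C(C)C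
F2 | step 6 | racemic 3-hydroxy-3-[2-methoxy-3-prenyl-4-(triisopropylsilyloxy)phenyl]-1-[4-(triisopropylsilyloxy)phenyl]propan-1-one | COc1c(C(O)CC(=O)c2ccc(O[Si](C(C)C)(C(C)C)C(C)C)cc2)ccc(O[Si](C(C)C)(C(C)C)C(C)C)c1CC=C(C)C
F3 | step 1 | 2-bromo-5-(triisopropylsilyloxy)phenol | Oc1cc(O[Si](C(C)C)(C(C)C)C(C)C)ccc1Br
F4 | step 1 | [4-bromo-3-(2-methylbut-3-yn-2-yloxy)phenoxy]triisopropylsilane | C#CC(C)(C)Oc1cc(O[Si](C(C)C)(C(C)C)C(C)C)ccc1Br
F5 | step 1 | [4-bromo-3-(2-methylbut-3-en-2-yloxy)phenoxy]triisopropylsilane | C=CC(C)(C)Oc1cc(O[Si](C(C)C)(C(C)C)C(C)C)ccc1Br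
F6 | step 1 | 6-bromo-2-prenyl-3-(triisopropylsilyloxy)phenol | Oc1c(Br)ccc(O[Si](C(C)C)(C(C)C)C(C)C)c1CC=C(C)C
F7 | step 4 | (2-allyl-4-bromo-3-methoxyphenoxy)triisopropylsilane | COc1c(Br)ccc(O[Si](C(C)C)(C(C)C)C(C)C)c1CC=C
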